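**Retrosynthetic overview**
- The strategy rests on the two indole C3 side chains: each is a quaternary carbon bound to indole C3, two methyl groups and a vinyl group. Both C(quaternary)–CH=CH2 bonds are made last, by adding H and vinyl across the two C3-isopropenyl groups of a bis(N-tosylindol-5-yl) precursor with a cationic nickel hydride, one molecule of ethylene per isopropenyl group.
- The (E)-aryl–CH=CH–C(quaternary) link of that precursor is cut by Suzuki coupling of an (E)-alkenylboronate with 5-iodo-3-isopropenyl-1-tosylindole; the boronate comes from a neopentyl aldehyde by boron–Wittig olefination.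
- The ring C-methyl comes from an enol triflate (Negishi). The triflate derives from the regiodefined enolate of a copper-catalysed conjugate addition of the same indole building block to (R)-4-(silyloxymethyl)-4-methylcyclohex-2-enone, which sets the CH(aryl) centre.
- The cyclohexene, the only ring that is built, is formed first by an enantioselective Diels–Alder reaction of methacrolein with a 1-amino-3-siloxybutadiene, which sets the quaternary centre; the indole rings come from 5-iodoindole.

Key step: step 14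

Assumption: the TADDOL enantiomer that gives the (1R) quaternary centre in step 1 can be chosen by trial.

**Step 1**
Reactants: 1 methacrolein; 2 (E)-3-(tert-butyldimethylsilyloxy)-N,N-dimethylbuta-1,3-dien-1-amine
Product: 4 [(1R,2S)-2-(dimethylamino)-1-methyl-4-(tert-butyldimethylsilyloxy)cyclohex-3-en-1-yl]methanol, via Diels–Alder aldehyde 3 (not isolated)
Conditions: trans-2,2-dimethyl-α,α,α′,α′-tetra(1-naphthyl)-1,3-dioxolane-4,5-dimethanol (20 mol %, the enantiomer that gives the (1R) product), toluene, −80 °C; then LiAlH4, Et2O, −78 °C to rt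
Reagents that add atoms: none
Why: Hydrogen-bond-catalysed endo Diels–Alder reaction in which the TADDOL hydroxyl activates the aldehyde and shields one enantioface, so with the chosen enantiomer the quaternary carbon should be set as (R) (the amine-bearing centre follows from the endo mode and is removed in step 2), after which LiAlH4 reduces the neopentyl aldehyde in the same flask.

**Step 2**
Reactants: 4 [(1R,2S)-2-(dimethylamino)-1-methyl-4-(tert-butyldimethylsilyloxy)cyclohex-3-en-1-yl]methanol
Product: 5 (R)-4-(hydroxymethyl)-4-methylcyclohex-2-en-1-one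
Conditions: HF (48% aq.), MeCN, 0 °C to rt
Reagents that add atoms: none
Why: Acid cleavage of the silyl enol ether gives the ketone and the β-dimethylamino group leaves by E1cB-type β-elimination, giving the enone without touching the quaternary centre.

**Step 3**
Reactants: 5 (R)-4-(hydroxymethyl)-4-methylcyclohex-2-en-1-one
Product: 6 (R)-4-[(tert-butyldiphenylsilyloxy)methyl]-4-methylcyclohex-2-en-1-one
Conditions: TBDPSCl, imidazole, DMF, rt
Reagents that add atoms: tert-butyldiphenylsilyl chloride, CC(C)(C)[Si](Cl)(c1ccccc1)c1ccccc1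
Why: Standard silylation of a primary alcohol; the bulky silyl ether is inert to organometallics and makes the CH2O arm clearly larger than the methyl group for step 7.

**Step 4**
Reactants: 7 5-iodoindole
Product: 8 3-acetyl-5-iodoindole
Conditions: Et2AlCl, CH2Cl2, 0 °C; then AcCl, 0 °C
Reagents that add atoms: acetyl chloride, CC(Cl)=O
Why: Friedel–Crafts acylation of the N-aluminated free indole, which is selective for C3 and tolerates the aryl iodide.

**Step 5**
Reactants: 8 3-acetyl-5-iodoindole
Product: 9 3-acetyl-5-iodo-1-tosylindole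
Conditions: NaH, THF, 0 °C; then TsCl, rt
Reagents that add atoms: p-toluenesulfonyl chloride, Cc1ccc(S(Cl)(=O)=O)cc1
Why: N-sulfonylation of the acidic 3-acylindole N–H via its sodium salt.

**Step 6**
Reactants: 9 3-acetyl-5-iodo-1-tosylindole
Product: 10 5-iodo-3-isopropenyl-1-tosylindole
Conditions: Ph3PCH3Br, KOtBu, THF, 0 °C to rt
Reagents that add atoms: methyltriphenylphosphonium bromide, C[P+](c1ccccc1)(c1ccccc1)c1ccccc1.[Br-]
Why: Wittig methylenation of the aryl methyl ketone, whose carbonyl is made more electrophilic by the N-sulfonyl group.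

**Step 7**
Reactants: 10 5-iodo-3-isopropenyl-1-tosylindole; 6 (R)-4-[(tert-butyldiphenylsilyloxy)methyl]-4-methylcyclohex-2-en-1-one
Product: 12 5-[(1S,6R)-6-[(tert-butyldiphenylsilyloxy)methyl]-6-methyl-3-(trimethylsilyloxy)cyclohex-2-en-1-yl]-3-isopropenyl-1-tosylindole, via arylmagnesium chloride 11 (not isolated)
Conditions: iPrMgCl·LiCl, THF, −20 °C; then CuBr·SMe2 (10 mol %), 6, Me3SiCl, DMPU, −78 to −40 °C
Reagents that add atoms: trimethylsilyl chloride, C[Si](C)(C)Cl
Why: Iodine–magnesium exchange followed by copper-catalysed, silyl-chloride-accelerated conjugate addition of the aryl Grignard reagent; the aryl group should enter C3 axially on the face anti to the silyloxymethyl arm (cis to methyl), setting the new centre as (S), and the enolate is trapped as the silyl enol ether with its double bond fixed toward the aryl-bearing carbon.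

**Step 8**
Reactants: 12 5-[(1S,6R)-6-[(tert-butyldiphenylsilyloxy)methyl]-6-methyl-3-(trimethylsilyloxy)cyclohex-2-en-1-yl]-3-isopropenyl-1-tosylindole
Product: 13 (3S,4R)-4-[(tert-butyldiphenylsilyloxy)methyl]-4-methyl-3-(3-isopropenyl-1-tosylindol-5-yl)cyclohex-1-en-1-yl trifluoromethanesulfonate
Conditions: CsF, PhNTf2, DME, rt
Reagents that add atoms: N-phenylbis(trifluoromethanesulfonimide), O=S(=O)(N(c1ccccc1)S(=O)(=O)C(F)(F)F)C(F)(F)F
Why: Fluoride-induced desilylation frees the enolate, which is O-sulfonylated faster than it equilibrates, so the enol triflate keeps the regiochemistry of step 7 without any strong base.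

**Step 9**
Reactants: 13 (3S,4R)-4-[(tert-butyldiphenylsilyloxy)methyl]-4-methyl-3-(3-isopropenyl-1-tosylindol-5-yl)cyclohex-1-en-1-yl trifluoromethanesulfonate
Product: 14 5-[(1S,6R)-6-[(tert-butyldiphenylsilyloxy)methyl]-3,6-dimethylcyclohex-2-en-1-yl]-3-isopropenyl-1-tosylindole
Conditions: MeZnCl, Pd(PPh3)4 (5 mol %), THF, 50 °C
Reagents that add atoms: methylzinc chloride, C[Zn]Cl
Why: Negishi coupling of an alkenyl triflate with a methylzinc reagent, which places the ring methyl on the trisubstituted alkene at the required position and leaves the sulfonamide, silyl ether and isopropenyl group alone.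

**Step 10**
Reactants: 14 5-[(1S,6R)-6-[(tert-butyldiphenylsilyloxy)methyl]-3,6-dimethylcyclohex-2-en-1-yl]-3-isopropenyl-1-tosylindole
Product: 15 [(1R,2S)-2-(3-isopropenyl-1-tosylindol-5-yl)-1,4-dimethylcyclohex-3-en-1-yl]methanol
Conditions: Bu4NF, THF, 0 °C to rt
Reagents that add atoms: none
Why: Fluoride cleavage of the silyl ether; the N-tosylindole is stable to Bu4NF at room temperature.

**Step 11**
Reactants: 15 [(1R,2S)-2-(3-isopropenyl-1-tosylindol-5-yl)-1,4-dimethylcyclohex-3-en-1-yl]methanol
Product: 16 (1R,2S)-2-(3-isopropenyl-1-tosylindol-5-yl)-1,4-dimethylcyclohex-3-ene-1-carbaldehyde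
Conditions: Dess–Martin periodinane, NaHCO3, CH2Cl2, rt
Reagents that add atoms: none
Why: Dess–Martin oxidation of the neopentyl alcohol under buffered, non-acidic conditions; the aldehyde has no α-hydrogen and cannot epimerise.

**Step 12**
Reactants: 16 (1R,2S)-2-(3-isopropenyl-1-tosylindol-5-yl)-1,4-dimethylcyclohex-3-ene-1-carbaldehyde
Product: 17 3-isopropenyl-5-[(1R,6S)-3,6-dimethyl-6-[(E)-2-(4,4,5,5-tetramethyl-1,3,2-dioxaborolan-2-yl)vinyl]cyclohex-2-en-1-yl]-1-tosylindole
Conditions: CH2(Bpin)2, lithium 2,2,6,6-tetramethylpiperidide, THF, 0 °C; then 16, −78 °C to rt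
Reagents that add atoms: bis(4,4,5,5-tetramethyl-1,3,2-dioxaborolan-2-yl)methane, CC1(C)OB(CB2OC(C)(C)C(C)(C)O2)OC1(C)C
Why: Boron–Wittig olefination, in which the lithiated geminal bis(boronate) adds to the non-enolisable aldehyde and syn B–O elimination should give the (E)-alkenylboronate.

**Step 13**
Reactants: 17 3-isopropenyl-5-[(1R,6S)-3,6-dimethyl-6-[(E)-2-(4,4,5,5-tetramethyl-1,3,2-dioxaborolan-2-yl)vinyl]cyclohex-2-en-1-yl]-1-tosylindole; 10 5-iodo-3-isopropenyl-1-tosylindole
Product: 18 5-[(1R,6S)-3,6-dimethyl-6-[(E)-2-(3-isopropenyl-1-tosylindol-5-yl)vinyl]cyclohex-2-en-1-yl]-3-isopropenyl-1-tosylindole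
Conditions: PdCl2(dppf) (5 mol %), K3PO4, THF/H2O, 60 °C
Reagents that add atoms: none
Why: Suzuki–Miyaura coupling of the alkenylboronate with the aryl iodide, which proceeds with retention of the (E) geometry and involves no alkene insertion, so the isopropenyl groups are not touched.

**Step 14**
Reactants: 18 5-[(1R,6S)-3,6-dimethyl-6-[(E)-2-(3-isopropenyl-1-tosylindol-5-yl)vinyl]cyclohex-2-en-1-yl]-3-isopropenyl-1-tosylindole; 19 ethylene
Product: 22 3-(2-methylbut-3-en-2-yl)-5-[(1R,6S)-3,6-dimethyl-6-[(E)-2-[3-(2-methylbut-3-en-2-yl)-1-tosylindol-5-yl]vinyl]cyclohex-2-en-1-yl]-1-tosylindole, via ring-indole mono-adduct 20 (not isolated), via styryl-indole mono-adduct 21 (not isolated)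
Conditions: [Ni(C3H5)Br]2 (10 mol %), (S)-1,1′-binaphthyl-2,2′-diyl N,N-bis[(S)-1-phenylethyl]phosphoramidite (20 mol %), Na[B(3,5-(CF3)2C6H3)4] (20 mol %), ethylene (1 atm, excess), CH2Cl2, −70 to −40 °C, run until both isopropenyl groups are consumed
Reagents that add atoms: ethylene (the second of the two molecules taken up, one per isopropenyl group), C=C
Why: The cationic divalent nickel hydride formed from [Ni(C3H5)Br]2, the phosphoramidite and Na[B(3,5-(CF3)2C6H3)4] adds in the Markovnikov sense to a 1,1-disubstituted alkene to give a tertiary nickel alkyl at the carbon on indole C3 (stabilised as an η3-indolylmethyl species), ethylene inserts into this Ni–C bond and β-hydride elimination from the resulting primary alkyl releases the vinyl group and returns the hydride; the cycle runs once at each isopropenyl group, so two molecules of ethylene are consumed, the mono-adducts 20 and 21 converge on 22, two C(quaternary)–CH= bonds form and no ring closes. The closest known reaction type is the nickel-catalysed hydrovinylation of α-alkylstyrenes and vinylindoles with ethylene, which gives all-carbon quaternary benzylic centres. No new stereocentre arises because each new quaternary carbon carries two methyl groups, and the two existing centres lie far from the reacting carbons. The step needs chemoselectivity for the two isopropenyl groups over the (E)-1,2-disubstituted styryl alkene and the trisubstituted ring alkene; this is secured by the much slower hydride addition to these internal, hindered alkenes at low temperature with the bulky ligand. Selectivity for the heterodimer over ethylene oligomers and arene-alkene homodimers follows from the preference of the hydride for the conjugated alkene and from the crowded tertiary nickel alkyl, which accepts only ethylene. The product vinyl groups are neopentylic with no allylic hydrogen, so they should neither isomerise nor react again, and the N-tosyl groups protect the indoles from protonation and cationic dimerisation.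

**Step 15**
Reactants: 22 3-(2-methylbut-3-en-2-yl)-5-[(1R,6S)-3,6-dimethyl-6-[(E)-2-[3-(2-methylbut-3-en-2-yl)-1-tosylindol-5-yl]vinyl]cyclohex-2-en-1-yl]-1-tosylindole
Product: 23 3-(2-methylbut-3-en-2-yl)-5-[(E)-2-[(1S,2R)-1,4-dimethyl-2-[3-(2-methylbut-3-en-2-yl)-1H-indol-5-yl]cyclohex-3-en-1-yl]vinyl]-1H-indole (EANPDB:ANNO_00013)
Conditions: Cs2CO3, MeOH/THF (1:2), 60 °C
Reagents that add atoms: none
Why: Nucleophilic N-desulfonylation by methoxide at sulfur, a mild cleavage of N-tosylindoles that leaves all four alkenes and both stereocentres untouched.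

**Compound list**
1 | methacrolein | C=C(C)C=O | starting material
2 | (E)-3-(tert-butyldimethylsilyloxy)-N,N-dimethylbuta-1,3-dien-1-amine | CN(C)/C=C/C(=C)O[Si](C)(C)C(C)(C)C | starting material
3 | (1R,2S)-2-(dimethylamino)-1-methyl-4-(tert-butyldimethylsilyloxy)cyclohex-3-ene-1-carbaldehyde (endo adduct, not isolated) | O=C[C@]1(C)CCC(O[Si](C)(C)C(C)(C)C)=C[C@@H]1N(C)C | intermediate
4 | [(1R,2S)-2-(dimethylamino)-1-methyl-4-(tert-butyldimethylsilyloxy)cyclohex-3-en-1-yl]methanol | OC[C@]1(C)CCC(O[Si](C)(C)C(C)(C)C)=C[C@@H]1N(C)C | intermediate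
5 | (R)-4-(hydroxymethyl)-4-methylcyclohex-2-en-1-one | O=C1C=C[C@](C)(CO)CC1 | intermediate
6 | (R)-4-[(tert-butyldiphenylsilyloxy)methyl]-4-methylcyclohex-2-en-1-one | O=C1C=C[C@](C)(CO[Si](c2ccccc2)(c2ccccc2)C(C)(C)C)CC1 | intermediate
7 | 5-iodoindole | Ic1ccc2[nH]ccc2c1 | starting material
8 | 3-acetyl-5-iodoindole | CC(=O)c1c[nH]c2ccc(I)cc12 | intermediate
9 | 3-acetyl-5-iodo-1-tosylindole | CC(=O)c1cn(S(=O)(=O)c2ccc(C)cc2)c2ccc(I)cc12 | intermediate
10 | 5-iodo-3-isopropenyl-1-tosylindole | C=C(C)c1cn(S(=O)(=O)c2ccc(C)cc2)c2ccc(I)cc12 | intermediate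
11 | (3-isopropenyl-1-tosylindol-5-yl)magnesium chloride, LiCl complex (not isolated) | C=C(C)c1cn(S(=O)(=O)c2ccc(C)cc2)c2ccc([Mg]Cl)cc12 | intermediate
12 | 5-[(1S,6R)-6-[(tert-butyldiphenylsilyloxy)methyl]-6-methyl-3-(trimethylsilyloxy)cyclohex-2-en-1-yl]-3-isopropenyl-1-tosylindole | CC(C)(C)[Si](c1ccccc1)(c1ccccc1)OC[C@]1(C)CCC(O[Si](C)(C)C)=C[C@H]1c1ccc2n(S(=O)(=O)c3ccc(C)cc3)cc(C(C)=C)c2c1 | intermediate
13 | (3S,4R)-4-[(tert-butyldiphenylsilyloxy)methyl]-4-methyl-3-(3-isopropenyl-1-tosylindol-5-yl)cyclohex-1-en-1-yl trifluoromethanesulfonate | CC(C)(C)[Si](c1ccccc1)(c1ccccc1)OC[C@]1(C)CCC(OS(=O)(=O)C(F)(F)F)=C[C@H]1c1ccc2n(S(=O)(=O)c3ccc(C)cc3)cc(C(C)=C)c2c1 | intermediate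
14 | 5-[(1S,6R)-6-[(tert-butyldiphenylsilyloxy)methyl]-3,6-dimethylcyclohex-2-en-1-yl]-3-isopropenyl-1-tosylindole | CC(C)(C)[Si](c1ccccc1)(c1ccccc1)OC[C@]1(C)CCC(C)=C[C@H]1c1ccc2n(S(=O)(=O)c3ccc(C)cc3)cc(C(C)=C)c2c1 | intermediate
15 | [(1R,2S)-2-(3-isopropenyl-1-tosylindol-5-yl)-1,4-dimethylcyclohex-3-en-1-yl]methanol | OC[C@]1(C)CCC(C)=C[C@H]1c1ccc2n(S(=O)(=O)c3ccc(C)cc3)cc(C(C)=C)c2c1 | intermediate
16 | (1R,2S)-2-(3-isopropenyl-1-tosylindol-5-yl)-1,4-dimethylcyclohex-3-ene-1-carbaldehyde | O=C[C@]1(C)CCC(C)=C[C@H]1c1ccc2n(S(=O)(=O)c3ccc(C)cc3)cc(C(C)=C)c2c1 | intermediate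
17 | 3-isopropenyl-5-[(1R,6S)-3,6-dimethyl-6-[(E)-2-(4,4,5,5-tetramethyl-1,3,2-dioxaborolan-2-yl)vinyl]cyclohex-2-en-1-yl]-1-tosylindole | CC1(C)OB(/C=C/[C@]2(C)CCC(C)=C[C@H]2c2ccc3n(S(=O)(=O)c4ccc(C)cc4)cc(C(C)=C)c3c2)OC1(C)C | intermediate
18 | 5-[(1R,6S)-3,6-dimethyl-6-[(E)-2-(3-isopropenyl-1-tosylindol-5-yl)vinyl]cyclohex-2-en-1-yl]-3-isopropenyl-1-tosylindole (key-step precursor) | C=C(C)c1cn(S(=O)(=O)c2ccc(C)cc2)c2ccc(/C=C/[C@]3(C)CCC(C)=C[C@H]3c3ccc4n(S(=O)(=O)c5ccc(C)cc5)cc(C(C)=C)c4c3)cc12 | intermediate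
19 | ethylene | C=C | starting material
20 | 3-isopropenyl-5-[(E)-2-[(1S,2R)-1,4-dimethyl-2-[3-(2-methylbut-3-en-2-yl)-1-tosylindol-5-yl]cyclohex-3-en-1-yl]vinyl]-1-tosylindole (mono-adduct at the ring-bound indole, not isolated) | C=C(C)c1cn(S(=O)(=O)c2ccc(C)cc2)c2ccc(/C=C/[C@]3(C)CCC(C)=C[C@H]3c3ccc4n(S(=O)(=O)c5ccc(C)cc5)cc(C(C)(C)C=C)c4c3)cc12 | intermediate
21 | 3-isopropenyl-5-[(1R,6S)-3,6-dimethyl-6-[(E)-2-[3-(2-methylbut-3-en-2-yl)-1-tosylindol-5-yl]vinyl]cyclohex-2-en-1-yl]-1-tosylindole (mono-adduct at the styryl-bound indole, not isolated) | C=CC(C)(C)c1cn(S(=O)(=O)c2ccc(C)cc2)c2ccc(/C=C/[C@]3(C)CCC(C)=C[C@H]3c3ccc4n(S(=O)(=O)c5ccc(C)cc5)cc(C(C)=C)c4c3)cc12 | intermediate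
22 | N,N′-bis-tosyl target (key-step product) | C=CC(C)(C)c1cn(S(=O)(=O)c2ccc(C)cc2)c2ccc(/C=C/[C@]3(C)CCC(C)=C[C@H]3c3ccc4n(S(=O)(=O)c5ccc(C)cc5)cc(C(C)(C)C=C)c4c3)cc12 | intermediate
23 | EANPDB:ANNO_00013 | C=CC(C)(C)c1c[nH]c2ccc(/C=C/[C@]3(C)CCC(C)=C[C@H]3c3ccc4[nH]cc(C(C)(C)C=C)c4c3)cc12 | target

**Step count**
Total: 15 steps. Longest linear sequence: 12 steps (steps 1–3 and 7–15; the branch through steps 4–6 is equally long).

**Steps most likely to fail**

1. Step 14 (key step). The nickel hydride may also add to the styryl or ring alkene, moving the ring double bond into conjugation with the indole and eroding the CH(aryl) centre, or the reaction may stall after the first of the two hydrovinylations. The fallback sets out from 18 and comes back at 22. Hydroboration of both terminal 1,1-disubstituted alkenes with 9-borabicyclo[3.3.1]nonane (THF, 0 °C to rt), which should leave the internal alkenes alone, gives the bis(B-alkyl-9-borabicyclononane) F1. Oxidation with NaBO3·4H2O gives the bis(2-arylpropan-1-ol) F2, a mixture of epimers at the two new CH(CH3) carbons that does not matter. Dess–Martin oxidation gives the bis(2-arylpropanal) F3. Double α-methylation of the aldehyde enolates (KOtBu, MeI, THF, −40 °C) builds both quaternary carbons and gives the bis(2-aryl-2-methylpropanal) F4, in which the epimers have converged. Double Wittig methylenation (Ph3PCH3Br, KOtBu, THF) then gives 22.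

2. Step 7. Discrimination between the methyl and silyloxymethyl faces may be too small, so that part of the aryl group enters cis to the CH2O arm, or addition at the neopentyl-type β-carbon may be slow enough for 1,2-addition to compete. The fallback sets out from 11 and 6 and comes back at 12, replacing substrate control by catalyst control. Transmetalation of 11 with ZnCl2 gives the arylzinc chloride F5, which is added to 6 with [RhCl((S)-binap)]2 and Me3SiCl in THF at 20 °C (rhodium-catalysed asymmetric 1,4-addition with silyl trapping). The BINAP antipode is chosen by analogy with cyclohex-2-enone to deliver the aryl group to the face cis to methyl, and the same regiodefined silyl enol ether 12 results.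

3. Step 12. The bulky α-boryl carbanion may add slowly to the aldehyde on the quaternary carbon next to the aryl-bearing carbon, leaving conversion incomplete or lowering the E-selectivity of the elimination. The fallback sets out from 16 and comes back at 18. Wittig methylenation (Ph3PCH3Br, KOtBu, THF) gives 5-[(1R,6S)-3,6-dimethyl-6-vinylcyclohex-2-en-1-yl]-3-isopropenyl-1-tosylindole F6. A Heck reaction of F6 with 10 (Pd(OAc)2, Bu4NCl, NaHCO3, DMF, 70 °C) arylates the terminal carbon of the only monosubstituted alkene; because the neighbouring carbon is quaternary, β-hydride elimination can give only the (E)-styryl alkene 18.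

**Further compounds**
F1 | step 14 | bis(B-alkyl-9-borabicyclo[3.3.1]nonane) from twofold hydroboration of 18 | CC(CB1C2CCCC1CCC2)c1cn(S(=O)(=O)c2ccc(C)cc2)c2ccc(/C=C/[C@]3(C)CCC(C)=C[C@H]3c3ccc4n(S(=O)(=O)c5ccc(C)cc5)cc(C(C)CB5C6CCCC5CCC6)c4c3)cc12
F2 | step 14 | bis(1-hydroxypropan-2-yl) analogue of 18 (epimer mixture at the two CH(CH3) carbons) | CC(CO)c1cn(S(=O)(=O)c2ccc(C)cc2)c2ccc(/C=C/[C@]3(C)CCC(C)=C[C@H]3c3ccc4n(S(=O)(=O)c5ccc(C)cc5)cc(C(C)CO)c4c3)cc12
F3 | step 14 | bis(1-oxopropan-2-yl) analogue of 18 (epimer mixture at the two CH(CH3) carbons) | CC(C=O)c1cn(S(=O)(=O)c2ccc(C)cc2)c2ccc(/C=C/[C@]3(C)CCC(C)=C[C@H]3c3ccc4n(S(=O)(=O)c5ccc(C)cc5)cc(C(C)C=O)c4c3)cc12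
F4 | step 14 | bis(2-methyl-1-oxopropan-2-yl) analogue of 18 | CC(C)(C=O)c1cn(S(=O)(=O)c2ccc(C)cc2)c2ccc(/C=C/[C@]3(C)CCC(C)=C[C@H]3c3ccc4n(S(=O)(=O)c5ccc(C)cc5)cc(C(C)(C)C=O)c4c3)cc12
F5 | step 7 | (3-isopropenyl-1-tosylindol-5-yl)zinc chloride | C=C(C)c1cn(S(=O)(=O)c2ccc(C)cc2)c2ccc([Zn]Cl)cc12
F6 | step 12 | 5-[(1R,6S)-3,6-dimethyl-6-vinylcyclohex-2-en-1-yl]-3-isopropenyl-1-tosylindole | C=C[C@]1(C)CCC(C)=C[C@H]1c1ccc2n(S(=O)(=O)c3ccc(C)cc3)cc(C(C)=C)c2c1
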